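**Plan**

Numbering used: ring carbons C1–C10 (C4 bears the methyl, C10 the ester carbon C14); lactone carbons C11 (α), C12 (C=O), C13 (=CH2).
Cuts, in retrosynthetic order: C11=C13 (Horner–Wadsworth–Emmons with formaldehyde) and the C8 ester; C1=C10 of the ten-membered ring (ring-closing metathesis); C7–C11 of the γ-lactone; the O6–C12 acyl bond; C5–C6 (Nozaki–Hiyama–Kishi) between two achiral fragments.
Enabling feature: C7, the β-carbon of the lactone, lies between two oxygen-bearing carbons (C6–O of the lactone, C8–O of the methacrylate). C7–C8 can therefore be a trans-epoxide whose oxygen ends on C8, while O6 carries C11–C12 as a phosphonoacetate; one 5-exo opening makes C7–C11, closes the lactone and frees the C8 hydroxyl.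
Forward order: open chain, epoxide, γ-lactone (step 7), ten-membered carbocycle (step 8), methacrylate, exocyclic methylene. The phosphoryl group activates C11 for the key step, is the latent C13 methylene and leaves in the last step.
Stereochemistry: a Sharpless kinetic resolution selects C6 and sets C7/C8 (erythro trans-epoxide); C7 is inverted in the SN2 ring closure and C8 retained; C4=C5 (E) comes from syn-carboalumination and C1=C10 (C9 and C2 cis) from closure of the ten-membered ring.

Key step: step 7

**Route**

Step 1
Reactants: 1 hex-1-en-5-yne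
Product: 3 (1E)-1-iodo-2-methylhexa-1,5-diene, via alkenyldimethylalane 2 (not isolated)
Conditions: AlMe3, Cp2ZrCl2 (cat.), CH2Cl2, 0 to 23 °C; then I2, THF, −30 to 0 °C
Reagents that add atoms: trimethylaluminium C[Al](C)C; iodine II
Why: Negishi zirconium-catalysed carboalumination adds methyl and aluminium syn across the terminal alkyne (methyl to the internal carbon), and iodinolysis of the C–Al bond with retention should give the E trisubstituted vinyl iodide that becomes C4=C5, the isolated terminal alkene being inert to the achiral zirconocene.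

Step 2
Reactants: 4 methyl 2-(bromomethyl)prop-2-enoate
Product: 5 methyl 2-methylidenepent-4-enoate
Conditions: CH2=CHMgBr, CuI (cat.), THF, −78 to −30 °C
Reagents that add atoms: vinylmagnesium bromide C=C[Mg]Br
Why: Copper-catalysed allylic substitution of the bromide by the vinyl Grignard reagent (the SN2 and SN2′ pathways give the same product) should be much faster at low temperature than attack on the ester.

Step 3
Reactants: 5 methyl 2-methylidenepent-4-enoate
Product: 6 methyl (4E)-2-methylidene-6-oxohex-4-enoate
Conditions: (E)-but-2-enal (excess), second-generation Hoveyda–Grubbs catalyst (cat.), CH2Cl2, 40 °C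
Reagents that add atoms: (E)-but-2-enal C/C=C/C=O
Why: Olefin cross-metathesis of the monosubstituted alkene with an enal partner should give the E enal with loss of propene, the 1,1-disubstituted acrylate being too hindered and electron-poor to compete.

Step 4
Reactants: 3 (1E)-1-iodo-2-methylhexa-1,5-diene and 6 methyl (4E)-2-methylidene-6-oxohex-4-enoate
Product: 7 racemic methyl (4E,7E)-6-hydroxy-8-methyl-2-methylidenedodeca-4,7,11-trienoate
Conditions: CrCl2, NiCl2 (cat.), DMSO, 23 °C
Reagents that add atoms: none
Why: Nozaki–Hiyama–Kishi coupling, in which the alkenylchromium species formed from 3 with retention of olefin geometry should add 1,2 to the aldehyde only, leaving the acrylate ester and the acidic C9 methylene untouched and forming the C5–C6 bond with C6 racemic.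

Step 5
Reactants: 7 racemic methyl (4E,7E)-6-hydroxy-8-methyl-2-methylidenedodeca-4,7,11-trienoate
Product: 8 methyl 3-[(2R,3R)-3-[(1R,2E)-1-hydroxy-3-methylhepta-2,6-dien-1-yl]oxiran-2-yl]-2-methylidenepropanoate
Conditions: Ti(OiPr)4 (cat.), D-(−)-diisopropyl tartrate (cat.), t-BuOOH (0.6 equiv), 4 Å MS, CH2Cl2, −20 °C
Reagents that add atoms: tert-butyl hydroperoxide CC(C)(C)OO
Why: Sharpless kinetic resolution (Katsuki–Sharpless epoxidation), in which the D-(−)-tartrate complex should epoxidise the (S) alcohol fast at its E-disubstituted C7=C8 olefin on the face that gives the erythro trans-epoxide, fixing C7 and C8 and selecting C6, while the (R) alcohol is mismatched for this olefin and the C4=C5 olefin is slowed by its cis methyl group, so that at most half of 7 is converted.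

Step 6
Reactants: 8 methyl 3-[(2R,3R)-3-[(1R,2E)-1-hydroxy-3-methylhepta-2,6-dien-1-yl]oxiran-2-yl]-2-methylidenepropanoate
Product: 9 methyl 3-[(2R,3S)-3-[(1R,2E)-1-{[(diethoxyphosphoryl)acetyl]oxy}-3-methylhepta-2,6-dien-1-yl]oxiran-2-yl]-2-methylidenepropanoate
Conditions: (EtO)2P(O)CH2CO2H, EDC·HCl, DMAP (cat.), CH2Cl2, 0 to 23 °C
Reagents that add atoms: diethylphosphonoacetic acid CCOP(=O)(CC(=O)O)OCC
Why: Carbodiimide (Steglich) esterification under near-neutral conditions should acylate the secondary alcohol without opening or shifting the epoxide and installs the C11–C12 unit together with its phosphoryl activating group.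

Step 7
Reactants: 9 methyl 3-[(2R,3S)-3-[(1R,2E)-1-{[(diethoxyphosphoryl)acetyl]oxy}-3-methylhepta-2,6-dien-1-yl]oxiran-2-yl]-2-methylidenepropanoate
Product: 10 methyl (4R)-4-[(2R,3R)-4-(diethoxyphosphoryl)-2-[(1E)-2-methylhexa-1,5-dien-1-yl]-5-oxooxolan-3-yl]-4-hydroxy-2-methylidenebutanoate (epimers at the phosphorus-bearing carbon)
Conditions: DBU, LiClO4, MeCN (0.02 M), 23 to 45 °C; AcOH quench
Reagents that add atoms: none
Why: Proposed new method: DBU and lithium ion generate the chelated phosphonoacetate carbanion at C11, which attacks the neighbouring epoxide carbon C7 from the rear of its C–O bond in an SN2 opening, so that the C7–C11 bond and the γ-lactone (ring atoms O6, C12, C11, C7, C6) form together while the epoxide oxygen stays on C8 as the free hydroxyl. The closest known reactions are the intermolecular alkylation of phosphonoacetate anions by epoxides to α-phosphono-γ-lactones, the base-induced C-2 opening of carbamates of 2,3-epoxy alcohols and the Stork epoxynitrile cyclisation; what is new is a carbon nucleophile tethered through the ester oxygen. The ring closes in the 5-exo-tet mode, and because the carbanion is stabilised by the exocyclic phosphoryl group it need not stay coplanar with the ester carbonyl, which lifts the usual restriction on enolate-endo closures of five-membered rings. C7 is set by inversion at the epoxide carbon, C8 keeps its Sharpless configuration and C6 is untouched, so the trans-disubstituted lactone with the (R) carbinol at C8 should result, C11 forming as an inconsequential epimer mixture. The step needs attack at C7 and not at C8 (6-endo), secured by the shorter tether and the absence of any cation-stabilising group at C8. It must also outrun conjugate addition of the carbanion to the 2-substituted acrylate and lactonisation of the new C8 oxygen onto the methyl ester, secured by high dilution and by a weak base whose conjugate acid protonates the alkoxide at once.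

Step 8
Reactants: 10 methyl (4R)-4-[(2R,3R)-4-(diethoxyphosphoryl)-2-[(1E)-2-methylhexa-1,5-dien-1-yl]-5-oxooxolan-3-yl]-4-hydroxy-2-methylidenebutanoate
Product: 11 methyl (3aR,4R,6E,10E,11aR)-3-(diethoxyphosphoryl)-4-hydroxy-10-methyl-2-oxo-2,3,3a,4,5,8,9,11a-octahydrocyclodeca[b]furan-6-carboxylate (epimers at C3)
Conditions: second-generation Hoveyda–Grubbs catalyst (10 mol%), 1,2-dichloroethane (0.002 M), 60 °C, slow addition
Reagents that add atoms: none
Why: Ring-closing olefin metathesis, in which the catalyst should load on the monosubstituted C1 alkene and close onto the 1,1-disubstituted acrylate with loss of ethene, the new trisubstituted olefin forming ring-cis (C9 and C2 cis, the E enoate of the target) as the less strained geometry of a ten-membered ring, while the C4=C5 olefin, the phosphonate and the free hydroxyl are tolerated and the neutral medium keeps the C8 hydroxyl from attacking either ester.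

Step 9
Reactants: 11 methyl (3aR,4R,6E,10E,11aR)-3-(diethoxyphosphoryl)-4-hydroxy-10-methyl-2-oxo-2,3,3a,4,5,8,9,11a-octahydrocyclodeca[b]furan-6-carboxylate
Product: 12 methyl (3aR,4R,6E,10E,11aR)-3-(diethoxyphosphoryl)-10-methyl-4-[(2-methylprop-2-enoyl)oxy]-2-oxo-2,3,3a,4,5,8,9,11a-octahydrocyclodeca[b]furan-6-carboxylate (epimers at C3)
Conditions: methacrylic anhydride, Et3N, DMAP (cat.), CH2Cl2, 0 to 23 °C
Reagents that add atoms: methacrylic anhydride C=C(C)C(=O)OC(=O)C(C)=C
Why: DMAP-catalysed acyl transfer from the anhydride should esterify the secondary C8 alcohol with retention, and it is placed after ring closure so that the methacrylate olefin cannot compete in the metathesis and before the basic last step so that no free C8 alkoxide can attack the lactone or the C14 ester.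

Step 10
Reactants: 12 methyl (3aR,4R,6E,10E,11aR)-3-(diethoxyphosphoryl)-10-methyl-4-[(2-methylprop-2-enoyl)oxy]-2-oxo-2,3,3a,4,5,8,9,11a-octahydrocyclodeca[b]furan-6-carboxylate
Product: 13 methyl (3aR,4R,6E,10E,11aR)-10-methyl-3-methylidene-4-[(2-methylprop-2-enoyl)oxy]-2-oxo-2,3,3a,4,5,8,9,11a-octahydrocyclodeca[b]furan-6-carboxylate (CNP0317149.1)
Conditions: aq. HCHO (37%), K2CO3, THF, 0 to 23 °C
Reagents that add atoms: formaldehyde C=O
Why: Horner–Wadsworth–Emmons olefination of the α-phosphono lactone with formaldehyde under mild carbonate conditions should give the exocyclic C11=C13 methylene and remove both the phosphoryl helper and the undefined C11 centre, excess formaldehyde trapping the carbanion before it can add to the ring enoate and the other two esters surviving cold aqueous K2CO3.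

**Compound list**

1 | hex-1-en-5-yne | C=CCCC#C | starting material
2 | [(1E)-2-methylhexa-1,5-dien-1-yl]dimethylalane | C=CCC/C(C)=C/[Al](C)C | intermediate (not isolated)
3 | (1E)-1-iodo-2-methylhexa-1,5-diene | C=CCC/C(C)=C/I | intermediate
4 | methyl 2-(bromomethyl)prop-2-enoate | C=C(CBr)C(=O)OC | starting material
5 | methyl 2-methylidenepent-4-enoate | C=CCC(=C)C(=O)OC | intermediate
6 | methyl (4E)-2-methylidene-6-oxohex-4-enoate | O=C/C=C/CC(=C)C(=O)OC | intermediate
7 | methyl (4E,7E)-6-hydroxy-8-methyl-2-methylidenedodeca-4,7,11-trienoate (racemic) | C=CCC/C(C)=C/C(O)/C=C/CC(=C)C(=O)OC | intermediate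
8 | methyl 3-[(2R,3R)-3-[(1R,2E)-1-hydroxy-3-methylhepta-2,6-dien-1-yl]oxiran-2-yl]-2-methylidenepropanoate | C=CCC/C(C)=C/[C@@H](O)[C@H]1O[C@@H]1CC(=C)C(=O)OC | intermediate
9 | methyl 3-[(2R,3S)-3-[(1R,2E)-1-{[(diethoxyphosphoryl)acetyl]oxy}-3-methylhepta-2,6-dien-1-yl]oxiran-2-yl]-2-methylidenepropanoate | C=CCC/C(C)=C/[C@@H](OC(=O)CP(=O)(OCC)OCC)[C@H]1O[C@@H]1CC(=C)C(=O)OC | intermediate
10 | methyl (4R)-4-[(2R,3R)-4-(diethoxyphosphoryl)-2-[(1E)-2-methylhexa-1,5-dien-1-yl]-5-oxooxolan-3-yl]-4-hydroxy-2-methylidenebutanoate (epimers at the phosphorus-bearing carbon) | C=CCC/C(C)=C/[C@H]1OC(=O)C(P(=O)(OCC)OCC)[C@@H]1[C@H](O)CC(=C)C(=O)OC | intermediate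
11 | methyl (3aR,4R,6E,10E,11aR)-3-(diethoxyphosphoryl)-4-hydroxy-10-methyl-2-oxo-2,3,3a,4,5,8,9,11a-octahydrocyclodeca[b]furan-6-carboxylate (epimers at C3) | O[C@@H]1C/C(C(=O)OC)=C\CC/C(C)=C/[C@H]2OC(=O)C(P(=O)(OCC)OCC)[C@@H]21 | intermediate
12 | methyl (3aR,4R,6E,10E,11aR)-3-(diethoxyphosphoryl)-10-methyl-4-[(2-methylprop-2-enoyl)oxy]-2-oxo-2,3,3a,4,5,8,9,11a-octahydrocyclodeca[b]furan-6-carboxylate (epimers at C3) | C=C(C)C(=O)O[C@@H]1C/C(C(=O)OC)=C\CC/C(C)=C/[C@H]2OC(=O)C(P(=O)(OCC)OCC)[C@@H]21 | intermediate
13 | methyl (3aR,4R,6E,10E,11aR)-10-methyl-3-methylidene-4-[(2-methylprop-2-enoyl)oxy]-2-oxo-2,3,3a,4,5,8,9,11a-octahydrocyclodeca[b]furan-6-carboxylate | C=C(C)C(=O)O[C@@H]1C/C(C(=O)OC)=C\CC/C(C)=C/[C@H]2OC(=O)C(=C)[C@@H]21 | target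

**Step count**

Total steps: 10. Longest linear sequence: 9 steps (from 4, steps 2 to 10).

**Steps most likely to fail**

1. Step 7 (Proposed new method). The ester may stay in its extended conformation so that the carbanion never reaches C7, and intermolecular alkylation, attack at C8 or conjugate addition to the acrylate may take over. The fallback uses known chemistry, sets out from 8 and comes back at 13; it replaces the ester tether by a propargyl ether and makes the C7–C11 bond by a radical.
 - O-Propargylation of 8 (NaH, propargyl bromide, THF, 0 °C) gives methyl 3-[(2R,3S)-3-[(1R,2E)-3-methyl-1-(prop-2-yn-1-yloxy)hepta-2,6-dien-1-yl]oxiran-2-yl]-2-methylidenepropanoate F1.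
 - Cp2TiCl (from Cp2TiCl2 and Zn, THF, 23 °C) opens the epoxide homolytically at C7 (Nugent–RajanBabu opening, precedented for propargyl ethers of 2,3-epoxy alcohols). The C7 radical closes 5-exo-dig onto the alkyne trans to the C6 side chain and should give methyl (4R)-4-hydroxy-2-methylidene-4-[(2R,3R)-2-[(1E)-2-methylhexa-1,5-dien-1-yl]-4-methylideneoxolan-3-yl]butanoate F2.
 - Ring-closing metathesis under the step-8 conditions gives methyl (3aR,4R,6E,10E,11aR)-4-hydroxy-10-methyl-3-methylidene-2,3,3a,4,5,8,9,11a-octahydrocyclodeca[b]furan-6-carboxylate F3.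
 - Methacrylic anhydride, Et3N and DMAP give methyl (3aR,4R,6E,10E,11aR)-10-methyl-3-methylidene-4-[(2-methylprop-2-enoyl)oxy]-2,3,3a,4,5,8,9,11a-octahydrocyclodeca[b]furan-6-carboxylate F4.
 - Collins oxidation (CrO3·2C5H5N, CH2Cl2) of the ring CH2 that is both allylic to the exocyclic methylene and next to oxygen then gives 13.

2. Step 8. Oligomerisation through cross-metathesis of the terminal alkenes may outrun closure onto the hindered acrylate, because the trans-lactone holds the two chains apart. The fallback sets out from 9 and comes back at 11; it inverts the order of the two ring closures. Compound 9 is treated with the same catalyst at high dilution and should give methyl (1S,2R,3E,7E,10R)-2-{[(diethoxyphosphoryl)acetyl]oxy}-4-methyl-11-oxabicyclo[8.1.0]undeca-3,7-diene-8-carboxylate F5, in which only the small epoxide ring constrains the chain. The step-7 conditions then close the lactone across the ten-membered ring to give 11.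

3. Step 5. Discrimination may be weak: the other enantiomer can be epoxidised at its C4=C5 olefin, and the doubly allylic alcohol can ionise on the titanium Lewis acid, which lowers both purity and yield. The fallback sets out from 6 (with 3) and comes back at 8; it makes the epoxide by reagent control before the carbinol centre exists.
 - Luche reduction of 6 (NaBH4, CeCl3·7H2O, MeOH, 0 °C) gives methyl (4E)-6-hydroxy-2-methylidenehex-4-enoate F6.
 - Sharpless asymmetric epoxidation (Ti(OiPr)4, D-(−)-diethyl tartrate, t-BuOOH, 4 Å MS, CH2Cl2, −20 °C) gives methyl 3-[(2R,3R)-3-(hydroxymethyl)oxiran-2-yl]-2-methylidenepropanoate F7, without the loss inherent in a resolution.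
 - Dess–Martin oxidation gives methyl 3-[(2R,3S)-3-formyloxiran-2-yl]-2-methylidenepropanoate F8.
 - Nozaki–Hiyama–Kishi addition of 3 (CrCl2, NiCl2 cat., DMSO) should give 8 as the major Felkin–Anh (erythro) diastereomer, the C6 epimer being removed by chromatography.

**Further compounds**

F1 | step 7 | methyl 3-[(2R,3S)-3-[(1R,2E)-3-methyl-1-(prop-2-yn-1-yloxy)hepta-2,6-dien-1-yl]oxiran-2-yl]-2-methylidenepropanoate | C=CCC/C(C)=C/[C@@H](OCC#C)[C@H]1O[C@@H]1CC(=C)C(=O)OC
F2 | step 7 | methyl (4R)-4-hydroxy-2-methylidene-4-[(2R,3R)-2-[(1E)-2-methylhexa-1,5-dien-1-yl]-4-methylideneoxolan-3-yl]butanoate | C=CCC/C(C)=C/[C@H]1OCC(=C)[C@@H]1[C@H](O)CC(=C)C(=O)OC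
F3 | step 7 | methyl (3aR,4R,6E,10E,11aR)-4-hydroxy-10-methyl-3-methylidene-2,3,3a,4,5,8,9,11a-octahydrocyclodeca[b]furan-6-carboxylate | O[C@@H]1C/C(C(=O)OC)=C\CC/C(C)=C/[C@H]2OCC(=C)[C@@H]21
F4 | step 7 | methyl (3aR,4R,6E,10E,11aR)-10-methyl-3-methylidene-4-[(2-methylprop-2-enoyl)oxy]-2,3,3a,4,5,8,9,11a-octahydrocyclodeca[b]furan-6-carboxylate | C=C(C)C(=O)O[C@@H]1C/C(C(=O)OC)=C\CC/C(C)=C/[C@H]2OCC(=C)[C@@H]21
F5 | step 8 | methyl (1S,2R,3E,7E,10R)-2-{[(diethoxyphosphoryl)acetyl]oxy}-4-methyl-11-oxabicyclo[8.1.0]undeca-3,7-diene-8-carboxylate | [C@@H]1(OC(=O)CP(=O)(OCC)OCC)/C=C(C)/CC/C=C(C(=O)OC)\C[C@H]2O[C@@H]21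
F6 | step 5 | methyl (4E)-6-hydroxy-2-methylidenehex-4-enoate | OC/C=C/CC(=C)C(=O)OC
F7 | step 5 | methyl 3-[(2R,3R)-3-(hydroxymethyl)oxiran-2-yl]-2-methylidenepropanoate | OC[C@H]1O[C@@H]1CC(=C)C(=O)OC
F8 | step 5 | methyl 3-[(2R,3S)-3-formyloxiran-2-yl]-2-methylidenepropanoate | O=C[C@H]1O[C@@H]1CC(=C)C(=O)OC
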